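**Retrosynthetic overview**

1. Locants follow the target SMILES after the acetoxy oxygen: C1 (CHOAc), C2, C3 (CMe), O4, C5, C6, C7 (CHBr), C8 (CMe2), O9, C10 (CMe), C11, C12, C13 (CHOH). The strategy rests on one feature: O4 links C3 and C5 while the next carbon C10 carries O9, so the ether ring C3–O4–C5–C10–C11–C1–C2 of the 2-oxabicyclo[3.2.2]nonane is a 2-oxabicyclo[2.2.2]octane (O4 on C10) enlarged by C5.
2. Tetrahydropyran (C8–O9, C7–Br) ⇐ bromonium closure of the C10 hydroxyl on a C7=C8 prenyl olefin; prenyl ⇐ allyl by cross-metathesis.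
3. Oxepane bridge ⇐ 1,2-shift of O4 from C10 to C5 in a C5 mesylate, with water entering at C10. The chain is kept as allyl during the shift, because a trisubstituted homoallylic olefin would itself displace the sulfonate.
4. Mesylate ⇐ allylation of a C5 lactol (C5–C6). Cineole-type ether ⇐ anti opening of a C3–C13 epoxide by the C10 hydroxyl on a cis-fused γ-lactone (C1–O–C5(=O)–C10), whose convex face also fixes C10 by methylation.
5. Lactone ⇐ glyoxylate aldol (C10–C11) on the silyl dienol ether from Birch reduction of silylated p-cresol, then cis reduction at C1. Ring order: carbocycle (from the arene), γ-lactone (temporary), 2-oxabicyclo[2.2.2]octane, oxepane (key step), tetrahydropyran.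

Key step: step 13

Remark (assumption): the syn/anti sense of the glyoxylate aldol of 4 is not established, so 6–8 are drawn for the syn adduct. Because C10 is set anew in step 5, only the ring centre C11 matters, and the ligand antipode used is the one that makes the major adduct (1S) at the ring carbon.

**Route**

Step 1
Reactants: 1 p-cresol; 2 tert-butyldimethylsilyl chloride
Product: 3 tert-butyldimethyl(4-methylphenoxy)silane
Conditions: TBSCl, imidazole, DMF, rt
Reagents that add atoms: tert-butyldimethylsilyl chloride, CC(C)(C)[Si](C)(C)Cl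
Why: O-silylation of a phenol with a silyl chloride and imidazole is routine and protects the oxygen that becomes the C1 oxygen.

Step 2
Reactants: 3 aryl silyl ether
Product: 4 tert-butyldimethyl[(4-methylcyclohexa-1,4-dien-1-yl)oxy]silane
Conditions: Li, NH3(l), THF, t-BuOH, −78 °C; NH4Cl
Reagents that add atoms: none
Why: Birch reduction of a para-disubstituted aryl ether leaves both substituted carbons sp2, so the enol ether C1=C11 and the C3=C13 olefin are in place regiospecifically, and a TBS aryl ether should survive the dissolving metal.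

Step 3
Reactants: 4 silyl dienol ether; 5 ethyl glyoxylate
Product: 6 ethyl (2S)-2-(TBS-oxy)-2-[(1S)-4-methyl-6-oxocyclohex-3-en-1-yl]acetate
Conditions: [Sc(Ph-pybox)Cl2]SbF6 (10 mol %, antipode as in the remark), CH2Cl2, −78 °C
Reagents that add atoms: ethyl glyoxylate, CCOC(=O)C=O
Why: A catalytic enantioselective Mukaiyama aldol addition forms C10–C11 with transfer of silicon to the aldolate oxygen; the chiral Lewis acid chelates the glyoxylate and selects its face, and the open transition state then fixes the enol face and thereby C11.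

Step 4
Reactants: 6 keto ester
Product: 8 cis-fused silyloxy γ-lactone, via hydroxy ester 7 (not isolated)
Conditions: L-Selectride, THF, −78 °C to 0 °C; aq. NH4Cl
Reagents that add atoms: none
Why: The bulky hydride attacks the C1 ketone from the equatorial side, anti to the C11 side chain, so the new C1 alkoxide is cis to that chain (substrate control) and closes onto the ester as a cis-fused lactone.

Step 5
Reactants: 8 lactone; 9 iodomethane
Product: 10 (3R,3aR,7aS)-3-(TBS-oxy)-3,6-dimethyl-3a,4,7,7a-tetrahydro-1-benzofuran-2(3H)-one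
Conditions: LDA, THF, −78 °C; MeI, DMPU, −78 to −40 °C
Reagents that add atoms: iodomethane, CI
Why: Alkylation of the α-silyloxy lactone enolate takes place on the convex face of the cis-fused bicycle (syn to H11), which puts methyl exo and the C10 oxygen endo over the carbocycle and fixes C10 whatever its configuration in 8.

Step 6
Reactants: 10 methylated lactone; 11 mCPBA
Product: 12 C3–C13 epoxide of 10 on the face anti to the lactone
Conditions: mCPBA, NaHCO3, CH2Cl2, 0 °C
Reagents that add atoms: mCPBA, OOC(=O)c1cccc(Cl)c1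
Why: Prilezhaev epoxidation of the trisubstituted olefin should occur on the face opposite the fused lactone and the endo silyloxy group, which sets C3 and C13 by substrate control with the epoxide anti to the C11 side chain.

Step 7
Reactants: 12 epoxy lactone
Product: 14 tricyclic hydroxy lactone, via epoxy alcohol 13 (not isolated)
Conditions: HF (48 % aq.), MeCN, 0 °C to rt
Reagents that add atoms: none
Why: Acidic desilylation frees the tertiary C10 hydroxyl, which opens the protonated epoxide at the tertiary carbon C3 with inversion (acid-mediated epoxy-alcohol cyclisation, as in cineole formation from terpineol epoxide); this closes the 2-oxabicyclo[2.2.2]octane and leaves the C13 hydroxyl anti to the ether bridge.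

Step 8
Reactants: 14 hydroxy lactone; 15 tert-butyldimethylsilyl triflate
Product: 16 C13 TBS ether of 14
Conditions: TBSOTf, 2,6-lutidine, CH2Cl2, 0 °C
Reagents that add atoms: tert-butyldimethylsilyl triflate, CC(C)(C)[Si](C)(C)OS(=O)(=O)C(F)(F)F
Why: Silylation of the only free hydroxyl with a silyl triflate is reliable even next to the quaternary C3.

Step 9
Reactants: 16 silyl lactone
Product: 17 lactol (C5 anomers)
Conditions: DIBAL-H, CH2Cl2, −78 °C; Rochelle salt
Reagents that add atoms: none
Why: Partial reduction of a γ-lactone with DIBAL-H at low temperature stops at the lactol and brings C5 to the aldehyde oxidation level.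

Step 10
Reactants: 17 lactol; 18 (+)-B-allyldiisopinocampheylborane
Product: 19 diol (1-OH, (5R)-5-OH, 5-allyl)
Conditions: (+)-Ipc2B(allyl) (salt-free, 2.5 equiv), Et2O, −78 °C to rt; NaOH, H2O2
Reagents that add atoms: (+)-B-allyldiisopinocampheylborane, C=CCB([C@H]1C[C@H]2C[C@@H]([C@@H]1C)C2(C)C)[C@H]1C[C@H]2C[C@@H]([C@@H]1C)C2(C)C
Why: Brown allylation of the open hydroxy-aldehyde form of the lactol forms C5–C6; the reagent derived from (−)-α-pinene delivers allyl to the Re face of the C5 aldehyde through the chair transition state and gives the (5R) carbinol by reagent control.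

Step 11
Reactants: 19 diol; 20 acetic anhydride
Product: 21 C1 monoacetate
Conditions: Ac2O (1.1 equiv), pyridine, DMAP (cat.), CH2Cl2, −20 °C
Reagents that add atoms: acetic anhydride, CC(=O)OC(C)=O
Why: Acylation should favour the ring hydroxyl at C1 over the C5 hydroxyl, which is neopentylic (next to the fully substituted C10) and acylates much more slowly.

Step 12
Reactants: 21 monoacetate; 22 methanesulfonyl chloride
Product: 23 C5 mesylate (key-step precursor)
Conditions: MsCl, Et3N, CH2Cl2, 0 °C
Reagents that add atoms: methanesulfonyl chloride, CS(=O)(=O)Cl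
Why: Sulfonylation through sulfene is little affected by hindrance and converts the remaining C5 hydroxyl into the mesylate with retention.

Step 13
Reactants: 23 mesylate; 24 water
Product: 26 ring-expanded tertiary alcohol, via bicyclic oxonium ion 25 (not isolated)
Conditions: H2O–1,4-dioxane (1:1), 2,6-lutidine, 80 °C
Reagents that add atoms: water, O
Why: The ether oxygen O4 displaces the C5 mesylate from the rear (3-exo-tet) to give the C5–O4–C10 oxonium ion 25, and water opens this three-membered ring at the tertiary carbon C10 with cleavage of C10–O4, so that O4 ends on C5 and the new hydroxyl O9 on C10. The closest known reaction is the stereospecific ring expansion of tetrahydrofurans and tetrahydropyrans that carry an exocyclic α-sulfonate, which runs by solvolysis through a bicyclic oxonium ion and also works with a tertiary ring carbon; here it is applied to a bridged ether. No chain end closes a ring: the O4–C10 bridge of the 2-oxabicyclo[2.2.2]octane takes up C5 and becomes the seven-membered ring of the 2-oxabicyclo[3.2.2]nonane. Both new stereocentres come from two invertive displacements, so C5 (R to S) is controlled by the carbinol configuration set in step 10 and C10 (R to S) by the configuration set in step 5. The step needs O4 to outrun other neighbouring groups and water to attack C10 and not C5 or C3: the chain end is a monosubstituted vinyl group, a poor homoallylic participant (a prenyl olefin would compete, hence the methyls are added afterwards); C3 is a bridgehead whose rear side lies inside the cage; and C10 is tertiary while C5 is secondary. The C1 acetate lies on the side from which C10 is attacked, and if it captures C10 first the dioxanium ion is hydrolysed to the same alcohol.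

Step 14
Reactants: 26 allyl alcohol; 27 2-methyl-2-butene
Product: 28 prenyl tertiary alcohol
Conditions: Grubbs II (5 mol %), 2-methyl-2-butene/CH2Cl2, 40 °C
Reagents that add atoms: 2-methyl-2-butene, CC=C(C)C
Why: Olefin cross-metathesis of a terminal olefin with excess 2-methyl-2-butene is the standard conversion of allyl into prenyl and tolerates the free tertiary alcohol.

Step 15
Reactants: 28 prenyl alcohol; 29 N-bromosuccinimide
Product: 30 C13 TBS ether of the target
Conditions: NBS, HFIP, 4 Å MS, 0 °C
Reagents that add atoms: N-bromosuccinimide, O=C1CCC(=O)N1Br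
Why: In this bromoetherification the C10 hydroxyl opens the C7–C8 bromonium ion at the tertiary carbon C8 (6-endo, Markovnikov) anti to bromine; the chair transition state with C7–Br equatorial and C5–O4 axial avoids a 1,3-diaxial contact between C11 and a C8 methyl and should give the (7S) bromide (substrate control).

Step 16
Reactants: 30 silyl ether
Product: 31 target
Conditions: HF·pyridine, THF–pyridine, 0 °C to rt
Reagents that add atoms: none
Why: Fluoride cleavage of the secondary TBS ether under mildly acidic conditions leaves the acetate, the secondary bromide and the ether rings untouched.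

**Compound list**

1 | p-cresol | Cc1ccc(O)cc1 | starting material
2 | tert-butyldimethylsilyl chloride | CC(C)(C)[Si](C)(C)Cl | starting material
3 | tert-butyldimethyl(4-methylphenoxy)silane | Cc1ccc(O[Si](C)(C)C(C)(C)C)cc1 | intermediate
4 | tert-butyldimethyl[(4-methylcyclohexa-1,4-dien-1-yl)oxy]silane | CC1=CCC(O[Si](C)(C)C(C)(C)C)=CC1 | intermediate
5 | ethyl glyoxylate | CCOC(=O)C=O | starting material
6 | ethyl (2S)-2-[(tert-butyldimethylsilyl)oxy]-2-[(1S)-4-methyl-6-oxocyclohex-3-en-1-yl]acetate | CCOC(=O)[C@@H](O[Si](C)(C)C(C)(C)C)[C@@H]1CC=C(C)CC1=O | intermediate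
7 | ethyl (2S)-2-[(tert-butyldimethylsilyl)oxy]-2-[(1R,6S)-6-hydroxy-4-methylcyclohex-3-en-1-yl]acetate (formed as its lithium alkoxide, not isolated) | CCOC(=O)[C@@H](O[Si](C)(C)C(C)(C)C)[C@@H]1CC=C(C)C[C@@H]1O | intermediate
8 | (3S,3aR,7aS)-3-[(tert-butyldimethylsilyl)oxy]-6-methyl-3a,4,7,7a-tetrahydro-1-benzofuran-2(3H)-one | O=C1O[C@H]2CC(C)=CC[C@H]2[C@@H]1O[Si](C)(C)C(C)(C)C | intermediate
9 | iodomethane | CI | starting material
10 | (3R,3aR,7aS)-3-[(tert-butyldimethylsilyl)oxy]-3,6-dimethyl-3a,4,7,7a-tetrahydro-1-benzofuran-2(3H)-one | O=C1O[C@H]2CC(C)=CC[C@H]2[C@@]1(C)O[Si](C)(C)C(C)(C)C | intermediate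
11 | 3-chloroperbenzoic acid | OOC(=O)c1cccc(Cl)c1 | starting material
12 | (3R,3aR,5R,6S,7aS)-3-[(tert-butyldimethylsilyl)oxy]-5,6-epoxy-3,6-dimethylhexahydro-1-benzofuran-2(3H)-one (epoxide anti to the lactone) | O=C1O[C@H]2C[C@]3(C)O[C@@H]3C[C@H]2[C@@]1(C)O[Si](C)(C)C(C)(C)C | intermediate
13 | desilylated epoxy alcohol of 12 (free C10–OH, not isolated) | O=C1O[C@H]2C[C@]3(C)O[C@@H]3C[C@H]2[C@@]1(C)O | intermediate
14 | tricyclic hydroxy lactone: 2-oxabicyclo[2.2.2]octane with O4 bridging C3 and C10, γ-lactone C1–O–C5(=O)–C10, 13-OH anti to the ether bridge; (1S,3R,10R,11R,13R) | O=C1O[C@H]2C[C@@]3(C)O[C@]1(C)[C@@H]2C[C@H]3O | intermediate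
15 | tert-butyldimethylsilyl trifluoromethanesulfonate | CC(C)(C)[Si](C)(C)OS(=O)(=O)C(F)(F)F | starting material
16 | 13-O-TBS ether of 14 | O=C1O[C@H]2C[C@@]3(C)O[C@]1(C)[C@@H]2C[C@H]3O[Si](C)(C)C(C)(C)C | intermediate
17 | lactol of 16 (C5 hemiacetal, both anomers) | OC1O[C@H]2C[C@@]3(C)O[C@]1(C)[C@@H]2C[C@H]3O[Si](C)(C)C(C)(C)C | intermediate
18 | (+)-B-allyldiisopinocampheylborane (from (−)-α-pinene) | C=CCB([C@H]1C[C@H]2C[C@@H]([C@@H]1C)C2(C)C)[C@H]1C[C@H]2C[C@@H]([C@@H]1C)C2(C)C | starting material
19 | cineole-type diol: 1-OH, 13-OTBS, C10 bearing methyl and the (5R)-CH(OH)CH2CH=CH2 chain; (1S,3R,5R,10R,11R,13R) | O[C@H]1C[C@@]2(C)O[C@@](C)([C@H](O)CC=C)[C@@H]1C[C@H]2O[Si](C)(C)C(C)(C)C | intermediate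
20 | acetic anhydride | CC(=O)OC(C)=O | starting material
21 | 1-O-acetate of 19 (5-OH free) | CC(=O)O[C@H]1C[C@@]2(C)O[C@@](C)([C@H](O)CC=C)[C@@H]1C[C@H]2O[Si](C)(C)C(C)(C)C | intermediate
22 | methanesulfonyl chloride | CS(=O)(=O)Cl | starting material
23 | cineole-type ether with 1-OAc, 13-OTBS, (5R)-5-mesylate and allyl chain; (1S,3R,5R,10R,11R,13R) | CC(=O)O[C@H]1C[C@@]2(C)O[C@@](C)([C@H](OS(C)(=O)=O)CC=C)[C@@H]1C[C@H]2O[Si](C)(C)C(C)(C)C | intermediate
24 | water | O | starting material
25 | bicyclic oxonium ion (O4 bonded to C3, C5 and C10) as its methanesulfonate, not isolated | CC(=O)O[C@H]1C[C@@]2(C)[O+]3[C@@H](CC=C)[C@@]3(C)[C@@H]1C[C@H]2O[Si](C)(C)C(C)(C)C.CS(=O)(=O)[O-] | intermediate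
26 | 2-oxabicyclo[3.2.2]nonane with O4 bridging C3 and C5, 10-OH, 5-allyl, 1-OAc, 13-OTBS; (1S,3R,5S,10S,11R,13R) | CC(=O)O[C@H]1C[C@@]2(C)O[C@@H](CC=C)[C@@](C)(O)[C@@H]1C[C@H]2O[Si](C)(C)C(C)(C)C | intermediate
27 | 2-methyl-2-butene | CC=C(C)C | starting material
28 | 5-prenyl analogue of 26 | CC(=O)O[C@H]1C[C@@]2(C)O[C@@H](CC=C(C)C)[C@@](C)(O)[C@@H]1C[C@H]2O[Si](C)(C)C(C)(C)C | intermediate
29 | N-bromosuccinimide | O=C1CCC(=O)N1Br | starting material
30 | 13-O-TBS ether of the target; (7S)-bromide | CC(=O)O[C@H]1C[C@@]2(C)O[C@H]3C[C@H](Br)C(C)(C)O[C@@]3(C)[C@@H]1C[C@H]2O[Si](C)(C)C(C)(C)C | intermediate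
31 | CNP0247588.2; (1S,3R,5S,7S,10S,11R,13R) | CC(=O)O[C@H]1C[C@@]2(C)O[C@H]3C[C@H](Br)C(C)(C)O[C@@]3(C)[C@@H]1C[C@H]2O | target

**Totals**

Total step count: 16. Longest linear sequence: 16 steps (from p-cresol).

**Steps most likely to fail**

1. Step 13. The mesylate may ionise without help from O4, leading to elimination or a hydride or methyl shift. Water may return at C5, giving back 21 with net retention. The opened ion may lose a proton at C10, or the C1 acetate may capture C10 and end with the acetyl group on the tertiary oxygen.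
Fallback (from 12, back at 26): the same oxonium ion is made from the ether-forming side by an epoxide cascade. DIBAL-H reduces 12 to the epoxy lactol F1. Brown allylation with 18 gives the epoxy diol F2. Acetylation at C1 as in step 11 gives the acetate F3, and mesylation as in step 12 gives the mesylate F4. TBAF in THF unmasks the C10 alkoxide, which displaces the mesylate and forms the diepoxide F5 with C5 inverted. BF3·OEt2 in wet CH2Cl2 at −40 °C (or PPTS) activates the ring epoxide, the side-chain epoxide oxygen attacks C3, and water opens the epoxonium ion at C10 to give the bicyclic diol F6. Silylation of the secondary C13 hydroxyl (TBSCl, imidazole) then gives 26.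

2. Step 15. The bromonium ion may form on either olefin face and close through the competing chair, which gives the C7 epimer. The hydroxyl may attack C7 in a 5-exo mode and give a tetrahydrofuran. Solvent or bromide may capture the ion.
Fallback (from 28, back at 30): C7 is fixed by reagent control before ring closure. Shi epoxidation (D-fructose-derived ketone, Oxone, buffered MeCN–DMM–H2O, 0 °C) should give the (7R)-epoxide F7, which must be kept free of acid. Li2NiBr4 in THF opens it at the less hindered C7 with inversion and gives the bromohydrin F8. BF3·OEt2 in MeNO2 at −20 °C ionises the C8 hydroxyl with bromine participation, and the C10 hydroxyl closes the single bromonium ion at C8 to give 30.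

3. Step 3. Face selection of the glyoxylate may be poor, or the syn/anti ratio may be low, which lowers the enantiomeric purity at C11 once C10 is reset. The TBS enol ether may turn over slowly, and the β,γ-enone may move into conjugation.
Fallback (from 4, back at 8): auxiliary control replaces catalyst control. SnCl4-promoted Mukaiyama aldol of 4 with (−)-8-phenylmenthyl glyoxylate (CH2Cl2, −78 °C) gives the hydroxy ester F9, and the diastereomers can be separated at this stage. TBSOTf and 2,6-lutidine give the silyl ether F10. L-Selectride as in step 4 reduces the ketone, and lactonisation releases the auxiliary alcohol and gives 8.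

**Further compounds**

F1 | step 13 | epoxy lactol from 12 (C5 hemiacetal, both anomers) | OC1O[C@H]2C[C@]3(C)O[C@@H]3C[C@H]2[C@@]1(C)O[Si](C)(C)C(C)(C)C
F2 | step 13 | epoxy diol: 1-OH, (5R)-5-OH with allyl, 10-OTBS, C3–C13 epoxide | O[C@H]1C[C@]2(C)O[C@@H]2C[C@H]1[C@@](C)(O[Si](C)(C)C(C)(C)C)[C@H](O)CC=C
F3 | step 13 | 1-O-acetate of F2 | CC(=O)O[C@H]1C[C@]2(C)O[C@@H]2C[C@H]1[C@@](C)(O[Si](C)(C)C(C)(C)C)[C@H](O)CC=C
F4 | step 13 | 5-O-mesylate of F3 | CC(=O)O[C@H]1C[C@]2(C)O[C@@H]2C[C@H]1[C@@](C)(O[Si](C)(C)C(C)(C)C)[C@H](OS(C)(=O)=O)CC=C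
F5 | step 13 | diepoxide: C3–C13 oxirane and C5–C10 oxirane, 1-OAc, allyl on C5 | CC(=O)O[C@H]1C[C@]2(C)O[C@@H]2C[C@H]1[C@@]3(C)O[C@H]3CC=C
F6 | step 13 | 2-oxabicyclo[3.2.2]nonane diol: 10-OH, 13-OH, 1-OAc, 5-allyl | CC(=O)O[C@H]1C[C@@]2(C)O[C@@H](CC=C)[C@@](C)(O)[C@@H]1C[C@H]2O
F7 | step 15 | (7R)-7,8-epoxide of 28 | CC(=O)O[C@H]1C[C@@]2(C)O[C@@H](C[C@H]3OC3(C)C)[C@@](C)(O)[C@@H]1C[C@H]2O[Si](C)(C)C(C)(C)C
F8 | step 15 | (7S)-7-bromo-8-hydroxy derivative of 28 | CC(=O)O[C@H]1C[C@@]2(C)O[C@@H](C[C@H](Br)C(C)(C)O)[C@@](C)(O)[C@@H]1C[C@H]2O[Si](C)(C)C(C)(C)C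
F9 | step 3 | (−)-8-phenylmenthyl (2S)-2-hydroxy-2-[(1S)-4-methyl-6-oxocyclohex-3-en-1-yl]acetate | CC(C)(c1ccccc1)[C@@H]1CC[C@@H](C)C[C@H]1OC(=O)[C@@H](O)[C@@H]1CC=C(C)CC1=O
F10 | step 3 | O-TBS ether of F9 | CC(C)(c1ccccc1)[C@@H]1CC[C@@H](C)C[C@H]1OC(=O)[C@@H](O[Si](C)(C)C(C)(C)C)[C@@H]1CC=C(C)CC1=O
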